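**Retrosynthetic overview**
- Feature: in the central benzene (ring A) the carbon bearing CH2OH and the carbon bearing the alkyne are neighbours, so the pair is a phthalide in disguise (lactone C=O on the alkyne-bearing carbon, OCH2 on the other). Going on round ring A come the carbon bearing Cm (the methide carbon with rings C and D), the carbon bearing phenol ring B and two CH carbons. In the bicyclic intermediates these are C7a (C=O), C7 (Cm), C6 (ring B), the two CH carbons and C3a (CH2O). C6, the two CH carbons and C3a are the footprint of a 1-aryl diene; C7a and C7 are that of an ynoate.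
- Endgame: quinone methide from acid ionisation of a Cm–OMe ether with MOM removal; ring E by Sonogashira coupling; C≡CH by Seyferth–Gilbert homologation of the lactol of the phthalide.
- Phthalide from DDQ dehydrogenation of the adduct of an intramolecular Diels–Alder reaction of a (2E,4E)-5-arylpentadienyl 4,4-diaryl-4-methoxybut-2-ynoate (new bonds C7–C6 and C7a–C3a).
- Ester from a dienol (4-hydroxybenzaldehyde, vinylogous Horner–Wadsworth–Emmons, reduction) and an ynoic acid (4,4'-dihydroxybenzophenone, ethynylation, O-methylation, carboxylation).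
- Ring order: rings B, C, D and E are bought as phenols; ring A and the γ-lactone close together in the key step; the lactone is opened again when the alkyne is made.

Key step: step 9

Remark on the chemistry: the target has no stereocentre. The cis pair of centres made in step 9 is removed in step 10 and the hemiacetal centre of the lactol from step 11 is removed in step 12, so chiral intermediates are used as racemates. Abbreviations: MOM = CH2OCH3; Ar = 4-(methoxymethoxy)phenyl.

**Step 1**
Reactants: 1 4-hydroxybenzaldehyde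
Product: 2 4-(methoxymethoxy)benzaldehyde
Conditions: NaH, MOMCl, DMF, 0 °C to rt
Reagents that add atoms: chloromethyl methyl ether, COCCl
Why: Williamson-type O-alkylation of the sodium phenoxide by the reactive α-chloro ether (MOM protection) is fast at 0 °C and leaves the aldehyde untouched.

**Step 2**
Reactants: 2 4-(methoxymethoxy)benzaldehyde; 3 triethyl 4-phosphonocrotonate
Product: 4 ethyl (2E,4E)-5-Ar-penta-2,4-dienoate
Conditions: LiN(SiMe3)2, THF, −78 °C to rt
Reagents that add atoms: none
Why: Vinylogous Horner–Wadsworth–Emmons olefination, in which the lithiated phosphonocrotonate reacts at the carbon next to phosphorus with the aromatic aldehyde and the stabilised phosphonate eliminates to the E alkene while the crotonate double bond stays E.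

**Step 3**
Reactants: 4 ethyl (2E,4E)-5-Ar-penta-2,4-dienoate
Product: 5 (2E,4E)-5-Ar-penta-2,4-dien-1-ol
Conditions: i-Bu2AlH, CH2Cl2, −78 to 0 °C; aq. potassium sodium tartrate
Reagents that add atoms: none
Why: 1,2-Reduction of the conjugated ester by i-Bu2AlH (two hydride transfers through the aldehyde) gives the allylic alcohol without touching the diene or the MOM ether.

**Step 4**
Reactants: 6 4,4'-dihydroxybenzophenone
Product: 7 bis[4-(methoxymethoxy)phenyl]methanone
Conditions: NaH, MOMCl, DMF, 0 °C to rt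
Reagents that add atoms: chloromethyl methyl ether, COCCl
Why: Double Williamson-type O-alkylation of the bis-phenoxide (MOM protection) proceeds as in step 1, the diaryl ketone being inert to NaH and the chloro ether.

**Step 5**
Reactants: 7 bis[4-(methoxymethoxy)phenyl]methanone
Product: 8 1,1-di-Ar-prop-2-yn-1-ol
Conditions: HC≡CMgBr, THF, 0 °C to rt; then H2O (pH 7 buffer)
Reagents that add atoms: ethynylmagnesium bromide, C#C[Mg]Br
Why: Nucleophilic 1,2-addition of the ethynyl Grignard reagent to the non-enolisable diaryl ketone gives the tertiary propargylic alkoxide, and the MOM acetals are inert to the reagent.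

**Step 6**
Reactants: 8 1,1-di-Ar-prop-2-yn-1-ol
Product: 9 3-methoxy-3,3-di-Ar-prop-1-yne
Conditions: NaH, MeI, THF, 0 °C to rt
Reagents that add atoms: iodomethane, CI
Why: Williamson etherification, in which NaH removes only the hydroxyl proton (the alkyne C–H is far less acidic) and the alkoxide is methylated by iodomethane under basic conditions that cannot ionise the diaryl carbinol centre.

**Step 7**
Reactants: 9 3-methoxy-3,3-di-Ar-prop-1-yne
Product: 11 4-methoxy-4,4-di-Ar-but-2-ynoic acid, via lithium acetylide 10 (not isolated)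
Conditions: n-BuLi, THF, −78 °C; CO2; cold dilute HCl to pH 3; crude acid used at once
Reagents that add atoms: carbon dioxide, O=C=O
Why: Deprotonation of the terminal alkyne and carboxylation of the lithium acetylide with CO2 is the standard route to alk-2-ynoic acids, and the cold, mildly acidic work-up spares the ionisable methyl ether and the MOM groups.

**Step 8**
Reactants: 11 4-methoxy-4,4-di-Ar-but-2-ynoic acid; 5 (2E,4E)-5-Ar-penta-2,4-dien-1-ol
Product: 12 (2E,4E)-5-Ar-penta-2,4-dien-1-yl 4-methoxy-4,4-di-Ar-but-2-ynoate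
Conditions: DCC, DMAP (cat.), CH2Cl2, 0 °C
Reagents that add atoms: none
Why: Steglich esterification (carbodiimide activation, DMAP acyl transfer) joins the primary dienol to the acid under neutral conditions at 0 °C, where the hindered β-carbon of the ynoate resists conjugate addition of DMAP and the dienol is not ionised.

**Step 9**
Reactants: 12 (2E,4E)-5-Ar-penta-2,4-dien-1-yl 4-methoxy-4,4-di-Ar-but-2-ynoate
Product: 13 racemic cis-7-[methoxy(di-Ar)methyl]-6-Ar-3a,6-dihydro-2-benzofuran-1(3H)-one (3a-H and 6-H on the same face; the (3aS,6S) enantiomer is drawn)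
Conditions: BHT (cat.), o-xylene (0.01 M, degassed), 150 °C, base-washed sealed tube
Reagents that add atoms: none
Why: Thermal intramolecular Diels–Alder reaction of a 2,4-pentadienyl alkynoate, the closest known reaction type being the cyclisation of such esters to 3a,6-dihydrophthalides: in the s-cis ester rotamer the ynoate adds in one concerted, suprafacial [4+2] event across the two termini of the (E,E)-diene. Ring A closes as a six-membered cyclohexa-1,4-diene through the new bonds C7a–C3a (ester-bearing alkyne carbon to the CH2O-bearing diene terminus) and C7–C6 (Cm-bearing alkyne carbon to the ring B terminus), and the five-membered γ-lactone closes through the same C7a–C3a bond, the ester O–CH2 and C=O forming the three-atom bridge that allows only the fused mode of addition. The stereocentres C3a and C6 are set together by the (E,E) geometry of the diene and the suprafacial addition, which place 3a-H and 6-H cis; the adduct is racemic, and both centres are removed in step 10, so no facial selectivity is required. The selectivity needed is regiochemical, ester-bearing carbon to the CH2O terminus and Cm-bearing carbon to the ring B terminus, and the tether enforces it against the electronic preference of a 1-aryl diene. High dilution favours the intramolecular path, BHT suppresses radical polymerisation of the diene, and base-washed glass keeps the doubly benzylic methyl ether from ionising at 150 °C. The weak point is steric, because the C7–C6 bond is made next to the fully substituted Cm, and this is why the step is reached by routine chemistry and tested early.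

**Step 10**
Reactants: 13 racemic cis-7-[methoxy(di-Ar)methyl]-6-Ar-3a,6-dihydro-2-benzofuran-1(3H)-one
Product: 14 7-[methoxy(di-Ar)methyl]-6-Ar-2-benzofuran-1(3H)-one
Conditions: DDQ, NaHCO3, CH2Cl2, 0 °C to rt
Reagents that add atoms: none
Why: Dehydrogenation of a cyclohexa-1,4-diene by DDQ (hydride abstraction from the doubly allylic, benzylic C6–H, then loss of the C3a proton) is driven by aromatisation of ring A, and the NaHCO3 buffer keeps the acidic hydroquinone from ionising the Cm methyl ether, which would open a path to loss of methanol.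

**Step 11**
Reactants: 14 7-[methoxy(di-Ar)methyl]-6-Ar-2-benzofuran-1(3H)-one
Product: 15 7-[methoxy(di-Ar)methyl]-6-Ar-1,3-dihydro-2-benzofuran-1-ol (racemic lactol)
Conditions: i-Bu2AlH, toluene/CH2Cl2, −78 °C; aq. potassium sodium tartrate
Reagents that add atoms: none
Why: Partial reduction of the lactone by i-Bu2AlH at −78 °C stops at the tetrahedral aluminium hemiacetal, which gives the lactol on work-up, the new hemiacetal centre being formed without control and lost in step 12.

**Step 12**
Reactants: 15 7-[methoxy(di-Ar)methyl]-6-Ar-1,3-dihydro-2-benzofuran-1-ol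
Product: 17 {2-ethynyl-3-[methoxy(di-Ar)methyl]-4-Ar-phenyl}methanol, via hydroxy aldehyde 16 (not isolated)
Conditions: dimethyl (1-diazo-2-oxopropyl)phosphonate, K2CO3, MeOH/THF, 0 °C to rt
Reagents that add atoms: dimethyl (1-diazo-2-oxopropyl)phosphonate, COP(=O)(OC)C(=[N+]=[N-])C(C)=O
Why: Seyferth–Gilbert homologation in the Ohira–Bestmann variant, in which methoxide cleaves the acetyl group of the reagent, the diazomethylphosphonate anion olefinates the aldehyde in equilibrium with the lactol, and loss of N2 with 1,2-hydrogen shift of the alkylidene carbene gives the terminal alkyne under base that leaves the MOM groups and the methyl ether untouched.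

**Step 13**
Reactants: 18 4-iodophenol
Product: 19 1-iodo-4-(methoxymethoxy)benzene
Conditions: NaH, MOMCl, DMF, 0 °C to rt
Reagents that add atoms: chloromethyl methyl ether, COCCl
Why: Williamson-type O-alkylation of the phenoxide (MOM protection) as in step 1, with the aryl iodide inert under these conditions.

**Step 14**
Reactants: 17 {2-ethynyl-3-[methoxy(di-Ar)methyl]-4-Ar-phenyl}methanol; 19 1-iodo-4-(methoxymethoxy)benzene
Product: 20 {2-(Ar-ethynyl)-3-[methoxy(di-Ar)methyl]-4-Ar-phenyl}methanol
Conditions: PdCl2(PPh3)2 (cat.), CuI (cat.), Et3N, THF, degassed, rt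
Reagents that add atoms: none
Why: Sonogashira coupling, in which oxidative addition of the aryl iodide to zerovalent palladium, transmetalation of the copper acetylide and reductive elimination form the sp–sp2 bond at the unhindered alkyne terminus at room temperature, where the free benzylic alcohol does not add to the alkyne.

**Step 15**
Reactants: 20 {2-(Ar-ethynyl)-3-[methoxy(di-Ar)methyl]-4-Ar-phenyl}methanol
Product: 22 selaginellin, via tetraphenol methyl ether 21 (not isolated)
Conditions: 2 M HCl, MeOH/THF, rt; then aq. NaHCO3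
Reagents that add atoms: none
Why: Acidic methanolysis cleaves the four aryl MOM acetals (the CH2 unit leaving as dimethoxymethane) and reversibly ionises the triaryl methyl ether, and on neutralisation the 4-hydroxyphenyl-stabilised cation loses methanol and a phenolic proton to give the quinone methide, the 1,6-elimination by which 4-hydroxytrityl derivatives give fuchsones.

**Compound list** (Ar = 4-(methoxymethoxy)phenyl)
1 | 4-hydroxybenzaldehyde | O=Cc1ccc(O)cc1 | starting material
2 | 4-(methoxymethoxy)benzaldehyde | COCOc1ccc(C=O)cc1 | intermediate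
3 | triethyl 4-phosphonocrotonate | CCOC(=O)/C=C/CP(=O)(OCC)OCC | starting material
4 | ethyl (2E,4E)-5-[4-(methoxymethoxy)phenyl]penta-2,4-dienoate | CCOC(=O)/C=C/C=C/c1ccc(OCOC)cc1 | intermediate
5 | (2E,4E)-5-[4-(methoxymethoxy)phenyl]penta-2,4-dien-1-ol | OC/C=C/C=C/c1ccc(OCOC)cc1 | intermediate
6 | 4,4'-dihydroxybenzophenone | O=C(c1ccc(O)cc1)c1ccc(O)cc1 | starting material
7 | bis[4-(methoxymethoxy)phenyl]methanone | O=C(c1ccc(OCOC)cc1)c1ccc(OCOC)cc1 | intermediate
8 | 1,1-bis[4-(methoxymethoxy)phenyl]prop-2-yn-1-ol | C#CC(O)(c1ccc(OCOC)cc1)c1ccc(OCOC)cc1 | intermediate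
9 | 3-methoxy-3,3-bis[4-(methoxymethoxy)phenyl]prop-1-yne | C#CC(OC)(c1ccc(OCOC)cc1)c1ccc(OCOC)cc1 | intermediate
10 | lithium acetylide of 9 (1-lithio-3-methoxy-3,3-bis[4-(methoxymethoxy)phenyl]prop-1-yne) | [Li]C#CC(OC)(c1ccc(OCOC)cc1)c1ccc(OCOC)cc1 | intermediate (not isolated)
11 | 4-methoxy-4,4-bis[4-(methoxymethoxy)phenyl]but-2-ynoic acid | OC(=O)C#CC(OC)(c1ccc(OCOC)cc1)c1ccc(OCOC)cc1 | intermediate
12 | (2E,4E)-5-[4-(methoxymethoxy)phenyl]penta-2,4-dien-1-yl 4-methoxy-4,4-bis[4-(methoxymethoxy)phenyl]but-2-ynoate | COCOc1ccc(/C=C/C=C/COC(=O)C#CC(OC)(c2ccc(OCOC)cc2)c2ccc(OCOC)cc2)cc1 | intermediate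
13 | racemic cis-7-{methoxybis[4-(methoxymethoxy)phenyl]methyl}-6-[4-(methoxymethoxy)phenyl]-3a,6-dihydro-2-benzofuran-1(3H)-one ((3aS,6S) enantiomer drawn) | O=C1OC[C@H]2C=C[C@@H](c3ccc(OCOC)cc3)C(C(OC)(c3ccc(OCOC)cc3)c3ccc(OCOC)cc3)=C12 | intermediate
14 | 7-{methoxybis[4-(methoxymethoxy)phenyl]methyl}-6-[4-(methoxymethoxy)phenyl]-2-benzofuran-1(3H)-one | O=C1OCc2ccc(-c3ccc(OCOC)cc3)c(C(OC)(c3ccc(OCOC)cc3)c3ccc(OCOC)cc3)c12 | intermediate
15 | 7-{methoxybis[4-(methoxymethoxy)phenyl]methyl}-6-[4-(methoxymethoxy)phenyl]-1,3-dihydro-2-benzofuran-1-ol (racemic) | OC1OCc2ccc(-c3ccc(OCOC)cc3)c(C(OC)(c3ccc(OCOC)cc3)c3ccc(OCOC)cc3)c12 | intermediate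
16 | 2-(hydroxymethyl)-6-{methoxybis[4-(methoxymethoxy)phenyl]methyl}-5-[4-(methoxymethoxy)phenyl]benzaldehyde | O=Cc1c(CO)ccc(-c2ccc(OCOC)cc2)c1C(OC)(c1ccc(OCOC)cc1)c1ccc(OCOC)cc1 | intermediate (not isolated)
17 | {2-ethynyl-3-{methoxybis[4-(methoxymethoxy)phenyl]methyl}-4-[4-(methoxymethoxy)phenyl]phenyl}methanol | C#Cc1c(CO)ccc(-c2ccc(OCOC)cc2)c1C(OC)(c1ccc(OCOC)cc1)c1ccc(OCOC)cc1 | intermediate
18 | 4-iodophenol | Oc1ccc(I)cc1 | starting material
19 | 1-iodo-4-(methoxymethoxy)benzene | COCOc1ccc(I)cc1 | intermediate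
20 | {3-{methoxybis[4-(methoxymethoxy)phenyl]methyl}-4-[4-(methoxymethoxy)phenyl]-2-{[4-(methoxymethoxy)phenyl]ethynyl}phenyl}methanol | COCOc1ccc(C#Cc2c(CO)ccc(-c3ccc(OCOC)cc3)c2C(OC)(c2ccc(OCOC)cc2)c2ccc(OCOC)cc2)cc1 | intermediate
21 | 4,4'-{[3-(hydroxymethyl)-6-(4-hydroxyphenyl)-2-[(4-hydroxyphenyl)ethynyl]phenyl](methoxy)methylene}diphenol | COC(c1ccc(O)cc1)(c1ccc(O)cc1)c1c(-c2ccc(O)cc2)ccc(CO)c1C#Cc1ccc(O)cc1 | intermediate (not isolated)
22 | selaginellin, 4-{[3-(hydroxymethyl)-6-(4-hydroxyphenyl)-2-[(4-hydroxyphenyl)ethynyl]phenyl](4-hydroxyphenyl)methylidene}cyclohexa-2,5-dien-1-one | O=C1C=CC(=C(c2ccc(O)cc2)c2c(-c3ccc(O)cc3)ccc(CO)c2C#Cc2ccc(O)cc2)C=C1 | target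

**Step count**
Total step count: 15.
Longest linear sequence: 11 steps (steps 4 to 12, 14 and 15, from 6).

**Steps most likely to fail**

1. Step 9. The cycloaddition may be outrun by thermal decay of the triene. The reactive s-cis ester rotamer is sparsely populated, and bond formation next to the fully substituted Cm, in the orientation opposed to the electronic bias of the aryl diene, is slow. Ionisation of the methyl ether, ionisation of the aryl-stabilised pentadienyl ester or polymerisation of the diene may therefore consume the substrate first.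

Fallback (sets out from 5, uses 2 and 19, returns to the route at 17): Cm is carried through the cycloaddition as a ketone, which makes the alkyne flat at the reacting carbon and activated at both ends. Dienol 5 is esterified with propiolic acid (DCC, CH2Cl2, −20 °C) to (2E,4E)-5-Ar-penta-2,4-dien-1-yl prop-2-ynoate F1. Its lithium acetylide (LiN(SiMe3)2, THF, −78 °C) adds to aldehyde 2 to give racemic (2E,4E)-5-Ar-penta-2,4-dien-1-yl 4-hydroxy-4-Ar-but-2-ynoate F2. MnO2 in CH2Cl2 oxidises the benzylic propargylic alcohol to (2E,4E)-5-Ar-penta-2,4-dien-1-yl 4-Ar-4-oxobut-2-ynoate F3. This ynone ester should undergo the same tether-directed intramolecular Diels–Alder reaction in toluene at 80 to 110 °C, giving racemic cis-7-[4-(methoxymethoxy)benzoyl]-6-Ar-3a,6-dihydro-2-benzofuran-1(3H)-one F4. DDQ aromatises it to 7-[4-(methoxymethoxy)benzoyl]-6-Ar-2-benzofuran-1(3H)-one F5. The aryl Grignard reagent ArMgCl·LiCl, made from iodide 19 with i-PrMgCl·LiCl, should add at −78 °C to the ketone in preference to the lactone. The tertiary alkoxide then takes over the neighbouring acyl group, so the product is the ring-switched lactone 7-(hydroxymethyl)-3,3,4-tri-Ar-2-benzofuran-1(3H)-one F6, whose carbonyl carbon still sits on the ring A carbon that carries the alkyne in the target. i-Bu2AlH (toluene, −78 °C) reduces it to 7-(hydroxymethyl)-3,3,4-tri-Ar-1,3-dihydro-2-benzofuran-1-ol F7. The Ohira–Bestmann reagent (K2CO3, MeOH) converts the masked aldehyde into {2-ethynyl-3-[hydroxy(di-Ar)methyl]-4-Ar-phenyl}methanol F8. Pyridinium p-toluenesulfonate in methanol then exchanges only the ionisable tertiary hydroxyl for methoxy (SN1), which gives 17.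

2. Step 12. The olefination may stall because the carbonyl is tied up as the lactol and is shielded on both sides (Cm on one neighbouring ring carbon, CH2OH on the other), so the diazophosphonate anion is consumed by methanol before it adds.

Fallback (sets out from 14, returns at 17): the aldehyde is set free as such and met with a stronger nucleophile. LiAlH4 (THF, 0 °C) reduces the lactone to {3-[methoxy(di-Ar)methyl]-4-Ar-1,2-phenylene}dimethanol F9. t-BuPh2SiCl and imidazole (CH2Cl2) silylate the less hindered hydroxymethyl group, the one remote from Cm, giving {2-({[tert-butyl(diphenyl)silyl]oxy}methyl)-6-[methoxy(di-Ar)methyl]-5-Ar-phenyl}methanol F10. Dess–Martin periodinane buffered with NaHCO3 oxidises the remaining alcohol to 2-({[tert-butyl(diphenyl)silyl]oxy}methyl)-6-[methoxy(di-Ar)methyl]-5-Ar-benzaldehyde F11. Colvin homologation with lithiated trimethylsilyldiazomethane (Me3SiCHN2, LiN(i-Pr)2, THF, −78 °C to rt) gives tert-butyl{[2-ethynyl-3-[methoxy(di-Ar)methyl]-4-Ar-phenyl]methoxy}diphenylsilane F12. Bu4NF in THF removes the silyl group and gives 17.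

3. Step 15. While the MOM groups are being cleaved the Cm cation is long-lived. It may close onto ring B (five-membered ring, Friedel–Crafts), the benzylic hydroxyl may add to the acid-activated alkyne, and methoxymethyl cations may alkylate the freed phenols.

Fallback (sets out from 20, returns at 22): the cation is quenched by hydride as it forms and the quinone methide is made by oxidation at the end. Et3SiH with a little CF3CO2H (CH2Cl2, −20 °C; ionic hydrogenation of the trityl-type ether) gives {3-[di-Ar-methyl]-4-Ar-2-(Ar-ethynyl)phenyl}methanol F13. HCl in MeOH/THF then removes the four MOM groups from a molecule that has no ionisable centre, giving 4,4'-{[3-(hydroxymethyl)-6-(4-hydroxyphenyl)-2-[(4-hydroxyphenyl)ethynyl]phenyl]methylene}diphenol F14. One equivalent of DDQ (MeOH/dioxane, 0 °C) abstracts the triarylmethane hydride para to two hydroxyl groups, the known oxidation of 4-hydroxytriarylmethanes to fuchsones, and gives 22.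

**Further compounds**
F1 | step 9 | (2E,4E)-5-[4-(methoxymethoxy)phenyl]penta-2,4-dien-1-yl prop-2-ynoate | C#CC(=O)OC/C=C/C=C/c1ccc(OCOC)cc1
F2 | step 9 | (2E,4E)-5-[4-(methoxymethoxy)phenyl]penta-2,4-dien-1-yl 4-hydroxy-4-[4-(methoxymethoxy)phenyl]but-2-ynoate (racemic) | COCOc1ccc(/C=C/C=C/COC(=O)C#CC(O)c2ccc(OCOC)cc2)cc1
F3 | step 9 | (2E,4E)-5-[4-(methoxymethoxy)phenyl]penta-2,4-dien-1-yl 4-[4-(methoxymethoxy)phenyl]-4-oxobut-2-ynoate | COCOc1ccc(/C=C/C=C/COC(=O)C#CC(=O)c2ccc(OCOC)cc2)cc1
F4 | step 9 | racemic cis-7-[4-(methoxymethoxy)benzoyl]-6-[4-(methoxymethoxy)phenyl]-3a,6-dihydro-2-benzofuran-1(3H)-one | O=C1OC[C@H]2C=C[C@@H](c3ccc(OCOC)cc3)C(C(=O)c3ccc(OCOC)cc3)=C12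
F5 | step 9 | 7-[4-(methoxymethoxy)benzoyl]-6-[4-(methoxymethoxy)phenyl]-2-benzofuran-1(3H)-one | O=C1OCc2ccc(-c3ccc(OCOC)cc3)c(C(=O)c3ccc(OCOC)cc3)c12
F6 | step 9 | 7-(hydroxymethyl)-3,3,4-tris[4-(methoxymethoxy)phenyl]-2-benzofuran-1(3H)-one | O=C1OC(c2ccc(OCOC)cc2)(c2ccc(OCOC)cc2)c2c(-c3ccc(OCOC)cc3)ccc(CO)c12
F7 | step 9 | 7-(hydroxymethyl)-3,3,4-tris[4-(methoxymethoxy)phenyl]-1,3-dihydro-2-benzofuran-1-ol (racemic) | OC1OC(c2ccc(OCOC)cc2)(c2ccc(OCOC)cc2)c2c(-c3ccc(OCOC)cc3)ccc(CO)c12
F8 | step 9 | {2-ethynyl-3-{hydroxybis[4-(methoxymethoxy)phenyl]methyl}-4-[4-(methoxymethoxy)phenyl]phenyl}methanol | C#Cc1c(CO)ccc(-c2ccc(OCOC)cc2)c1C(O)(c1ccc(OCOC)cc1)c1ccc(OCOC)cc1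
F9 | step 12 | {3-{methoxybis[4-(methoxymethoxy)phenyl]methyl}-4-[4-(methoxymethoxy)phenyl]-1,2-phenylene}dimethanol | OCc1ccc(-c2ccc(OCOC)cc2)c(C(OC)(c2ccc(OCOC)cc2)c2ccc(OCOC)cc2)c1CO
F10 | step 12 | {2-({[tert-butyl(diphenyl)silyl]oxy}methyl)-6-{methoxybis[4-(methoxymethoxy)phenyl]methyl}-5-[4-(methoxymethoxy)phenyl]phenyl}methanol | CC(C)(C)[Si](OCc1ccc(-c2ccc(OCOC)cc2)c(C(OC)(c2ccc(OCOC)cc2)c2ccc(OCOC)cc2)c1CO)(c1ccccc1)c1ccccc1
F11 | step 12 | 2-({[tert-butyl(diphenyl)silyl]oxy}methyl)-6-{methoxybis[4-(methoxymethoxy)phenyl]methyl}-5-[4-(methoxymethoxy)phenyl]benzaldehyde | CC(C)(C)[Si](OCc1ccc(-c2ccc(OCOC)cc2)c(C(OC)(c2ccc(OCOC)cc2)c2ccc(OCOC)cc2)c1C=O)(c1ccccc1)c1ccccc1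
F12 | step 12 | tert-butyl{[2-ethynyl-3-{methoxybis[4-(methoxymethoxy)phenyl]methyl}-4-[4-(methoxymethoxy)phenyl]phenyl]methoxy}diphenylsilane | CC(C)(C)[Si](OCc1ccc(-c2ccc(OCOC)cc2)c(C(OC)(c2ccc(OCOC)cc2)c2ccc(OCOC)cc2)c1C#C)(c1ccccc1)c1ccccc1
F13 | step 15 | {3-{bis[4-(methoxymethoxy)phenyl]methyl}-4-[4-(methoxymethoxy)phenyl]-2-{[4-(methoxymethoxy)phenyl]ethynyl}phenyl}methanol | COCOc1ccc(C#Cc2c(CO)ccc(-c3ccc(OCOC)cc3)c2C(c2ccc(OCOC)cc2)c2ccc(OCOC)cc2)cc1
F14 | step 15 | 4,4'-{[3-(hydroxymethyl)-6-(4-hydroxyphenyl)-2-[(4-hydroxyphenyl)ethynyl]phenyl]methylene}diphenol | OCc1ccc(-c2ccc(O)cc2)c(C(c2ccc(O)cc2)c2ccc(O)cc2)c1C#Cc1ccc(O)cc1
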